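**Retrosynthetic overview**

Locants (bicyclo[3.3.1]nonane): C1 prenylated bridgehead, C2 ketone, C3 prenylated enol carbon, C4 enol C–OH, C5 benzoylated bridgehead, C6 CH2, C7 prenylated CH, C8 CMe2, C9 bridging ketone.
Last disconnection: the C7 prenyl group comes from a CH2–CHO group by Wittig olefination.
Key disconnection: C5–C9 (Claisen acylation) and C7–C8 (tertiary radical onto an enal), both in the cyclohexanone ring C1–C9–C5–C6–C7–C8. The enabling feature is that C5 lies between the C4 ketone and the benzoyl ketone and faces the C9 carbonyl, while C8 is a gem-dimethyl carbon on C1 that becomes 1,3-diaxial to the C5 arm once the trione ring C1–C2–C3–C4–C5–C9 exists.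
Ring order: an acyclic triketo ester closes the trione ring first (C5–C9), then the cyclohexanone ring (C7–C8), in the same flask; C5 and C7 follow from the resolved quaternary C1.
The acyclic precursor is assembled from diethyl isopropylidenemalonate (C9, C1, C8, C2), prenyl bromide, benzoylacetone (C3, C4, C5, benzoyl) and 2-vinyloxirane (C6, C7 and the two enal carbons).

Key step: step 9

Assumption: the route is written for the enantiomer of 1-phenylethylamine whose salt with the (R)-half-ester is the less soluble diastereomer.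
Remark: 1,3-dicarbonyl units are drawn as one tautomer; carbons flanked by two ketones in the open-chain polyketo esters are configurationally labile and left undefined.
Remark: the quaternary carbon bearing isopropenyl and prenyl is a 1,5-diene; all steps stay at or below 60 °C to avoid Cope rearrangement.

Step 1
Reactants: 1 diethyl 2-(propan-2-ylidene)propanedioate; 2 1-bromo-3-methylbut-2-ene
Product: 3 diethyl 2-(3-methylbut-2-en-1-yl)-2-(prop-1-en-2-yl)propanedioate
Conditions: NaH, THF/DMF, 0 → 23 °C
Reagents that add atoms: none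
Why: Deconjugative alkylation, in which γ-deprotonation of the alkylidene malonate gives a dienolate that attacks the allylic bromide through its α-carbon (SN2), should create the future C1 quaternary carbon with its isopropenyl and prenyl groups (still prochiral, two identical esters).

Step 2
Reactants: 3 diethyl 2-(3-methylbut-2-en-1-yl)-2-(prop-1-en-2-yl)propanedioate
Product: 4 rac-2-(ethoxycarbonyl)-5-methyl-2-(prop-1-en-2-yl)hex-4-enoic acid
Conditions: KOH (1.0 equiv), EtOH/H2O, 23 °C; then 1 M HCl, 0 °C
Reagents that add atoms: potassium hydroxide, [K+].[OH-]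
Why: Mono-saponification of a disubstituted malonate should stop at the half-ester because the carboxylate shields the second, neopentyl-like ester; the quaternary carbon becomes a stereocentre, here still racemic.

Step 3
Reactants: 4 rac-2-(ethoxycarbonyl)-5-methyl-2-(prop-1-en-2-yl)hex-4-enoic acid
Product: 5 1-phenylethylammonium (2R)-2-(ethoxycarbonyl)-5-methyl-2-(prop-1-en-2-yl)hex-4-enoate
Conditions: 1-phenylethylamine (0.5 equiv, enantiomer that precipitates the (R)-half-ester), EtOAc/heptane, crystallization to constant rotation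
Reagents that add atoms: 1-phenylethylamine, CC(N)c1ccccc1
Why: Classical resolution through diastereomeric salts, in which half an equivalent of amine precipitates the less soluble salt, should fix the future C1 as (R) after recrystallization.

Step 4
Reactants: 5 1-phenylethylammonium (2R)-2-(ethoxycarbonyl)-5-methyl-2-(prop-1-en-2-yl)hex-4-enoate
Product: 6 (2R)-2-(ethoxycarbonyl)-5-methyl-2-(prop-1-en-2-yl)hex-4-enoic acid
Conditions: 1 M HCl, Et2O, 0 °C
Reagents that add atoms: none
Why: Salt break by acid–base extraction; the quaternary stereocentre has no α-hydrogen and cannot racemize.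

Step 5
Reactants: 7 1-phenylbutane-1,3-dione; 2 1-bromo-3-methylbut-2-ene
Product: 8 7-methyl-1-phenyloct-6-ene-1,3-dione
Conditions: LiN(iPr)2 (2.1 equiv), THF, −78 → 0 °C; then 2, −78 → 0 °C; 1 M HCl
Reagents that add atoms: none
Why: γ-Alkylation of a β-diketone dianion, whose less stabilized terminal carbanion is the more nucleophilic site, should place the prenyl unit on the future C3 (SN2 on the allylic bromide).

Step 6
Reactants: 6 (2R)-2-(ethoxycarbonyl)-5-methyl-2-(prop-1-en-2-yl)hex-4-enoic acid; 8 7-methyl-1-phenyloct-6-ene-1,3-dione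
Product: 10 ethyl (2R)-2,4-bis(3-methylbut-2-en-1-yl)-3,5,7-trioxo-7-phenyl-2-(prop-1-en-2-yl)heptanoate, via acyl imidazolide 9 (not isolated)
Conditions: 6, 1,1'-carbonyldiimidazole, THF, 23 °C; added to 8 (2.2 equiv) pretreated with LiN(iPr)2 (4.4 equiv), THF, −78 °C; 1 M HCl at −78 °C
Reagents that add atoms: none
Why: Crossed Claisen acylation of the diketone dianion at its terminal carbanion by the acyl imidazolide (the far less reactive ethyl ester is spared) should form the C2–C3 bond; the quaternary centre has no α-hydrogen and is retained, and the new CH between two ketones is labile and irrelevant.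

Step 7
Reactants: 10 ethyl (2R)-2,4-bis(3-methylbut-2-en-1-yl)-3,5,7-trioxo-7-phenyl-2-(prop-1-en-2-yl)heptanoate
Product: 11 ethyl (2R,8E)-6-benzoyl-10-hydroxy-2,4-bis(3-methylbut-2-en-1-yl)-3,5-dioxo-2-(prop-1-en-2-yl)dec-8-enoate
Conditions: Pd(PPh3)4 (5 mol %), 2-vinyloxirane (1.05 equiv), THF, 0 → 23 °C
Reagents that add atoms: 2-vinyloxirane, C=CC1CO1
Why: Tsuji–Trost allylation with a vinyl epoxide, in which the alkoxide of the π-allyl-palladium intermediate deprotonates the most acidic and least hindered carbon (the CH2 between the benzoyl and C4 ketones) and that carbon attacks the distal allyl terminus, should give the E allylic alcohol and the C5–C6 bond; the new centre is enolizable and is fixed only in step 9.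

Step 8
Reactants: 11 ethyl (2R,8E)-6-benzoyl-10-hydroxy-2,4-bis(3-methylbut-2-en-1-yl)-3,5-dioxo-2-(prop-1-en-2-yl)dec-8-enoate
Product: 12 ethyl (2R,8E)-6-benzoyl-2,4-bis(3-methylbut-2-en-1-yl)-3,5,10-trioxo-2-(prop-1-en-2-yl)dec-8-enoate
Conditions: MnO2 (activated), CH2Cl2, 23 °C
Reagents that add atoms: none
Why: Allylic oxidation with MnO2 should convert the allylic alcohol into the E enal and leave the isolated alkenes and the enolized diketones untouched.

Step 9
Reactants: 12 ethyl (2R,8E)-6-benzoyl-2,4-bis(3-methylbut-2-en-1-yl)-3,5,10-trioxo-2-(prop-1-en-2-yl)dec-8-enoate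
Product: 14 2-[(1R,5S,7S)-5-benzoyl-4-hydroxy-8,8-dimethyl-1,3-bis(3-methylbut-2-en-1-yl)-2,9-dioxobicyclo[3.3.1]non-3-en-7-yl]acetaldehyde, via monocyclic trione 13 (not isolated)
Conditions: NaOEt (1.1 equiv), EtOH/THF, 0 → 40 °C; AcOH (0.1 equiv); then Fe(acac)3 (0.3 equiv), PhSiH3 (2.5 equiv), same flask, 60 °C; 1 M HCl
Reagents that add atoms: none
Why: Ethoxide forms the enolate of C5 (the carbon between the C4 ketone and the benzoyl ketone), which attacks the C9 ester carbonyl in a Claisen (Dieckmann-type) closure, 6-(enolendo)-exo-trig, of the trione ring C1–C2–C3–C4–C5–C9; this is the only six-membered C-acylation open to the chain and it is driven by the stabilized C2–C3–C4 trionate left after loss of ethoxide. Only then do C7 and C8 face each other as 1,3-diaxial substituents on C5 and C1, and the iron hydride made from Fe(acac)3 and PhSiH3 transfers a hydrogen atom to the CH2 end of the isopropenyl group to give the tertiary C8 radical, which adds 6-exo-trig to C7 of the enal and so closes the cyclohexanone ring C1–C9–C5–C6–C7–C8; the resulting α-formyl radical is reduced and protonated by ethanol. The closest known reaction types are the base-induced Claisen cyclization of polyketo esters to acylphloroglucinol-type triones and the iron-hydride-initiated reductive (Giese-type) cyclization of an alkene onto an enal. C5 is controlled by C1 through the bicycle: only the epimer of 13 with the C6 arm cis to the isopropenyl group can ring-close, so (R)-C1 enforces (S)-C5, and the Claisen closure is reversible under ethoxide so that the epimers of 13 can interconvert before the radical stage. C7 is controlled by the chair-like transition state of the radical closure, in which the CH=CH–CHO unit lies equatorial and away from the trione ring, which places the CH2CHO group exo. The step needs hydrogen-atom transfer to the isopropenyl group in the presence of two prenyl groups, which the higher reactivity of 1,1-disubstituted over trisubstituted alkenes toward metal hydrides should secure, and it needs the radical to form after ring closure, which the order of addition secures.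

Step 10
Reactants: 14 2-[(1R,5S,7S)-5-benzoyl-4-hydroxy-8,8-dimethyl-1,3-bis(3-methylbut-2-en-1-yl)-2,9-dioxobicyclo[3.3.1]non-3-en-7-yl]acetaldehyde
Product: 15 (1R,5S,7R)-5-benzoyl-4-hydroxy-8,8-dimethyl-1,3,7-tris(3-methylbut-2-en-1-yl)bicyclo[3.3.1]non-3-ene-2,9-dione
Conditions: isopropyltriphenylphosphonium iodide (3.2 equiv), KN(SiMe3)2 (3.0 equiv), THF, 0 °C; then 14, −78 → 0 °C
Reagents that add atoms: isopropyltriphenylphosphonium iodide, CC(C)[P+](c1ccccc1)(c1ccccc1)c1ccccc1.[I-]
Why: Wittig olefination with the non-stabilized isopropylidene ylide should turn the aldehyde into the prenyl group; one equivalent of ylide is consumed by the acidic enol, and the bridging and benzoyl ketones, both on quaternary carbons, are too hindered to react, so the three stereocentres are untouched.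

**Compound list**

1 | diethyl 2-(propan-2-ylidene)propanedioate | CCOC(=O)C(=C(C)C)C(=O)OCC | starting material
2 | 1-bromo-3-methylbut-2-ene | CC(C)=CCBr | starting material
3 | diethyl 2-(3-methylbut-2-en-1-yl)-2-(prop-1-en-2-yl)propanedioate | CCOC(=O)C(CC=C(C)C)(C(C)=C)C(=O)OCC | intermediate
4 | rac-2-(ethoxycarbonyl)-5-methyl-2-(prop-1-en-2-yl)hex-4-enoic acid | CCOC(=O)C(CC=C(C)C)(C(C)=C)C(O)=O | intermediate
5 | 1-phenylethylammonium (2R)-2-(ethoxycarbonyl)-5-methyl-2-(prop-1-en-2-yl)hex-4-enoate (one diastereomer; amine stereocentre left unspecified in the SMILES here and in step 3) | CCOC(=O)[C@](CC=C(C)C)(C(C)=C)C([O-])=O.CC([NH3+])c1ccccc1 | intermediate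
6 | (2R)-2-(ethoxycarbonyl)-5-methyl-2-(prop-1-en-2-yl)hex-4-enoic acid | CCOC(=O)[C@](CC=C(C)C)(C(C)=C)C(O)=O | intermediate
7 | 1-phenylbutane-1,3-dione | CC(=O)CC(=O)c1ccccc1 | starting material
8 | 7-methyl-1-phenyloct-6-ene-1,3-dione | CC(C)=CCCC(=O)CC(=O)c1ccccc1 | intermediate
9 | ethyl (2R)-2-(1H-imidazole-1-carbonyl)-5-methyl-2-(prop-1-en-2-yl)hex-4-enoate | CCOC(=O)[C@](CC=C(C)C)(C(C)=C)C(=O)n1ccnc1 | intermediate
10 | ethyl (2R)-2,4-bis(3-methylbut-2-en-1-yl)-3,5,7-trioxo-7-phenyl-2-(prop-1-en-2-yl)heptanoate | CCOC(=O)[C@](CC=C(C)C)(C(C)=C)C(=O)C(CC=C(C)C)C(=O)CC(=O)c1ccccc1 | intermediate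
11 | ethyl (2R,8E)-6-benzoyl-10-hydroxy-2,4-bis(3-methylbut-2-en-1-yl)-3,5-dioxo-2-(prop-1-en-2-yl)dec-8-enoate | CCOC(=O)[C@](CC=C(C)C)(C(C)=C)C(=O)C(CC=C(C)C)C(=O)C(C/C=C/CO)C(=O)c1ccccc1 | intermediate
12 | ethyl (2R,8E)-6-benzoyl-2,4-bis(3-methylbut-2-en-1-yl)-3,5,10-trioxo-2-(prop-1-en-2-yl)dec-8-enoate | CCOC(=O)[C@](CC=C(C)C)(C(C)=C)C(=O)C(CC=C(C)C)C(=O)C(C/C=C/C=O)C(=O)c1ccccc1 | intermediate
13 | (2E)-4-[(1S,5R)-1-benzoyl-2-hydroxy-3,5-bis(3-methylbut-2-en-1-yl)-4,6-dioxo-5-(prop-1-en-2-yl)cyclohex-2-en-1-yl]but-2-enal | O=C1[C@](CC=C(C)C)(C(C)=C)C(=O)C(CC=C(C)C)=C(O)[C@@]1(C/C=C/C=O)C(=O)c1ccccc1 | intermediate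
14 | 2-[(1R,5S,7S)-5-benzoyl-4-hydroxy-8,8-dimethyl-1,3-bis(3-methylbut-2-en-1-yl)-2,9-dioxobicyclo[3.3.1]non-3-en-7-yl]acetaldehyde | CC(C)=CCC1=C(O)[C@]2(C(=O)c3ccccc3)C[C@@H](CC=O)C(C)(C)[C@](CC=C(C)C)(C1=O)C2=O | intermediate
15 | (1R,5S,7R)-5-benzoyl-4-hydroxy-8,8-dimethyl-1,3,7-tris(3-methylbut-2-en-1-yl)bicyclo[3.3.1]non-3-ene-2,9-dione | CC(C)=CCC1=C(O)[C@]2(C(=O)c3ccccc3)C[C@@H](CC=C(C)C)C(C)(C)[C@](CC=C(C)C)(C1=O)C2=O | target

**Step count and risks**

Total step count: 10. Longest linear sequence: 9 steps (steps 1–4 and 6–10; step 5 is a one-step branch).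

Steps most likely to fail:

1. Step 9. The trione ring may close mainly with the arm on the face away from the isopropenyl group, the tertiary radical may be reduced before it reaches the enal, or the hydride may attack a prenyl alkene. Fallback (sets out from 12, comes back at 14): the two ring closures are separated and the enol is masked so that the C5 epimers can be separated. From 12, NaOEt in EtOH alone closes the trione ring to 13, which is isolated this time. Ac2O and pyridine convert it into the neutral enol acetate (2E)-4-[(1S,5R)-2-acetoxy-1-benzoyl-3,5-bis(3-methylbut-2-en-1-yl)-4,6-dioxo-5-(prop-1-en-2-yl)cyclohex-2-en-1-yl]but-2-enal F1, from which the unproductive C5 epimer is removed by chromatography. F1 is cyclized by hydrogen-atom transfer with Mn(dpm)3 (dpm = dipivaloylmethanate) and PhSiH3 in isopropanol to the acetate 2-[(1R,5S,7S)-4-acetoxy-5-benzoyl-8,8-dimethyl-1,3-bis(3-methylbut-2-en-1-yl)-2,9-dioxobicyclo[3.3.1]non-3-en-7-yl]acetaldehyde F2, and K2CO3 in MeOH removes the acetate to return to 14.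

2. Step 6. C-acylation at the congested acyl imidazolide may be slow, with proton transfer, attack at the ethyl ester or premature Claisen closure taking over. Fallback (sets out from 6 through 9, with 8; comes back at 10): the C2–C3 bond is made by aldol addition and oxidation instead of acylation. NaBH4 in THF/water reduces 9 to the alcohol ethyl (2R)-2-(hydroxymethyl)-5-methyl-2-(prop-1-en-2-yl)hex-4-enoate F3. Dess–Martin periodinane oxidizes it to the aldehyde ethyl (2R)-2-formyl-5-methyl-2-(prop-1-en-2-yl)hex-4-enoate F4. The dilithio dianion of 8 adds to F4 at −78 °C to give the aldol ethyl (2R)-3-hydroxy-2,4-bis(3-methylbut-2-en-1-yl)-5,7-dioxo-7-phenyl-2-(prop-1-en-2-yl)heptanoate F5, and a second Dess–Martin oxidation returns to 10.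

3. Step 7. The allyl-palladium species may be attacked by the wrong carbon (the prenyl-bearing CH between C2 and C4) or the benzoyl-flanked carbon may be allylated twice. Fallback (sets out from 8, comes back at 11): the arm is attached before the acylation, when the diketone has only one acidic carbon. Pd(PPh3)4 and 2-vinyloxirane convert 8 into (E)-2-(4-hydroxybut-2-en-1-yl)-7-methyl-1-phenyloct-6-ene-1,3-dione F6. TBSCl and imidazole protect the alcohol as (E)-2-[4-(tert-butyldimethylsilyloxy)but-2-en-1-yl]-7-methyl-1-phenyloct-6-ene-1,3-dione F7. Its dilithio dianion is acylated with 9 as in step 6 to give ethyl (2R,8E)-6-benzoyl-10-(tert-butyldimethylsilyloxy)-2,4-bis(3-methylbut-2-en-1-yl)-3,5-dioxo-2-(prop-1-en-2-yl)dec-8-enoate F8, and HF·pyridine removes the silyl group to return to 11.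

Further compounds
F1 | step 9 | (2E)-4-[(1S,5R)-2-acetoxy-1-benzoyl-3,5-bis(3-methylbut-2-en-1-yl)-4,6-dioxo-5-(prop-1-en-2-yl)cyclohex-2-en-1-yl]but-2-enal | O=C1[C@](CC=C(C)C)(C(C)=C)C(=O)C(CC=C(C)C)=C(OC(C)=O)[C@@]1(C/C=C/C=O)C(=O)c1ccccc1
F2 | step 9 | 2-[(1R,5S,7S)-4-acetoxy-5-benzoyl-8,8-dimethyl-1,3-bis(3-methylbut-2-en-1-yl)-2,9-dioxobicyclo[3.3.1]non-3-en-7-yl]acetaldehyde | CC(C)=CCC1=C(OC(C)=O)[C@]2(C(=O)c3ccccc3)C[C@@H](CC=O)C(C)(C)[C@](CC=C(C)C)(C1=O)C2=O
F3 | step 6 | ethyl (2R)-2-(hydroxymethyl)-5-methyl-2-(prop-1-en-2-yl)hex-4-enoate | CCOC(=O)[C@](CC=C(C)C)(C(C)=C)CO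
F4 | step 6 | ethyl (2R)-2-formyl-5-methyl-2-(prop-1-en-2-yl)hex-4-enoate | CCOC(=O)[C@](CC=C(C)C)(C(C)=C)C=O
F5 | step 6 | ethyl (2R)-3-hydroxy-2,4-bis(3-methylbut-2-en-1-yl)-5,7-dioxo-7-phenyl-2-(prop-1-en-2-yl)heptanoate | CCOC(=O)[C@](CC=C(C)C)(C(C)=C)C(O)C(CC=C(C)C)C(=O)CC(=O)c1ccccc1
F6 | step 7 | (E)-2-(4-hydroxybut-2-en-1-yl)-7-methyl-1-phenyloct-6-ene-1,3-dione | CC(C)=CCCC(=O)C(C/C=C/CO)C(=O)c1ccccc1
F7 | step 7 | (E)-2-[4-(tert-butyldimethylsilyloxy)but-2-en-1-yl]-7-methyl-1-phenyloct-6-ene-1,3-dione | CC(C)=CCCC(=O)C(C/C=C/CO[Si](C)(C)C(C)(C)C)C(=O)c1ccccc1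
F8 | step 7 | ethyl (2R,8E)-6-benzoyl-10-(tert-butyldimethylsilyloxy)-2,4-bis(3-methylbut-2-en-1-yl)-3,5-dioxo-2-(prop-1-en-2-yl)dec-8-enoate | CCOC(=O)[C@](CC=C(C)C)(C(C)=C)C(=O)C(CC=C(C)C)C(=O)C(C/C=C/CO[Si](C)(C)C(C)(C)C)C(=O)c1ccccc1
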